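The oxane ring is cut across C4–C5 and O1–C6 (oxane numbering: C2 carries methyl and the CH2CH2 link, C3 bromine, C6 methyl and the chlorohydrin arm). This retro-oxa-Diels–Alder exploits the 1-oxadiene pattern O1–C2–C3–C4 beside the fully substituted C6: methyl vinyl ketone adds to the triethylsilyl ether of (S)-1-chloro-3-methylbut-3-en-2-ol, creating both bonds and C6 in one step. Bromoketalisation then ties C2 and C3 into a frontalin-type 6,8-dioxabicyclo[3.2.1]octane, whose ketal carbon is alkynylated by the bromocyclohexanol ring (ring A, from geraniol by asymmetric bromocyclisation). Hydrogenation of the alkyne completes the target.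

Key step: step 4

Remark on labels: O1–C6 are the oxane atoms of the target as defined above, C1' is the carbinol carbon of the chlorohydrin arm; these labels are used for all intermediates.
Assumption: in the oxazaborolidine reduction (step 2) the isopropenyl group behaves as the larger ketone substituent, and in step 7 the catalyst enantiomer is the one that gives the 6R bromide.

Step 1
Reactants: 1 2-chloro-N-methoxy-N-methylacetamide; 2 isopropenylmagnesium bromide
Product: 3 1-chloro-3-methylbut-3-en-2-one
Conditions: THF, −20 → 0 °C; cold aq. HCl quench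
Reagents that add atoms: none
Why: Weinreb ketone synthesis, in which the magnesium-chelated tetrahedral adduct stops the addition at the ketone and the chloromethyl group is untouched at low temperature; no stereocentre is formed.

Step 2
Reactants: 3 1-chloro-3-methylbut-3-en-2-one
Product: 4 (2S)-1-chloro-3-methylbut-3-en-2-ol
Conditions: (S)-2-methyl-CBS-oxazaborolidine (10 mol %), catecholborane (1.5 equiv), toluene, −78 °C
Reagents that add atoms: none
Why: Corey–Bakshi–Shibata reduction, in which the isopropenyl group acts as the large and the chloromethyl group as the small substituent so that the (S)-catalyst should deliver hydride to give the (S)-carbinol C1', while catecholborane at −78 °C avoids hydroboration of the alkene.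

Step 3
Reactants: 4 (2S)-1-chloro-3-methylbut-3-en-2-ol
Product: 5 triethyl{[(2S)-1-chloro-3-methylbut-3-en-2-yl]oxy}silane
Conditions: Et3SiCl, imidazole, CH2Cl2, 0 °C
Reagents that add atoms: chlorotriethylsilane, CC[Si](Cl)(CC)CC
Why: Silyl ether formation, which prevents premature ketalisation of the enol ether made in step 4 and keeps the oxygen available as the internal nucleophile of step 5.

Step 4
Reactants: 5 triethyl{[(2S)-1-chloro-3-methylbut-3-en-2-yl]oxy}silane; 6 methyl vinyl ketone
Product: 7 (2S)-2-[(1S)-2-chloro-1-(triethylsilyloxy)ethyl]-2,6-dimethyl-3,4-dihydro-2H-pyran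
Conditions: 6 (5 equiv, added in portions), BHT (2 mol %), K2CO3 (trace), toluene, sealed tube, 170 °C
Reagents that add atoms: none
Why: Thermal inverse-electron-demand oxa-Diels–Alder reaction in which s-cis 6 is the 1-oxadiene (O1, C2, C3, C4) and the 1,1-disubstituted alkene of 5 the 2π partner, so that C4–C5 and O1–C6 form in one concerted, asynchronous [4+2] event with C–C bonding in the lead. The closest known case is the thermal cycloaddition of methyl vinyl ketone with 2-methylprop-2-en-1-ol that gives frontalin-type dihydropyrans. The only ring formed, the dihydropyran, is closed by this intermolecular [4+2] cycloaddition. The new quaternary centre C6 is controlled by the neighbouring silyloxy carbon C1': allylic 1,2-strain with the alkene methyl places the carbinol hydrogen outside, the silyloxy group inside and the chloromethyl group anti to the incoming oxadiene, which should favour the (S,S) (erythro) adduct. The step needs regioselectivity (oxygen to the substituted alkene carbon), which the attack of the nucleophilic CH2 terminus on the enone β-carbon secures, facial selectivity, which rests on the C1' stereocentre, and chemoselectivity over dimerisation of 6, which excess 6 and the inhibitor address; the enol ether, C–Cl and O–Si bonds should be stable without acid.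

Step 5
Reactants: 7 (2S)-2-[(1S)-2-chloro-1-(triethylsilyloxy)ethyl]-2,6-dimethyl-3,4-dihydro-2H-pyran
Product: 8 (1S,4R,5R,7S)-4-bromo-7-(chloromethyl)-1,5-dimethyl-6,8-dioxabicyclo[3.2.1]octane
Conditions: NBS (1.05 equiv), NaHCO3, MeCN, −30 → 0 °C, dark
Reagents that add atoms: N-bromosuccinimide, O=C1CCC(=O)N1Br
Why: Bromoetherification (bromoketalisation) of the enol ether, in which NBS brominates C3 while the silyloxy oxygen, able to reach C2 only from the face of its tether, captures the oxocarbenium carbon with loss of the silyl group, so that anti addition sets C3 (bromine trans to the new C2–O bond) and the ketal centre; ketals from any minor C6 epimer of 7 are diastereomers and should be separable here.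

Step 6
Reactants: 9 geraniol
Product: 10 tert-butyl geranyl carbonate
Conditions: Boc2O, DMAP (10 mol %), MeCN, rt
Reagents that add atoms: di-tert-butyl dicarbonate, CC(C)(C)OC(=O)OC(=O)OC(C)(C)C
Why: DMAP-catalysed acylation to the mixed carbonate, which installs the carbonyl oxygen that terminates the cyclisation of step 7.

Step 7
Reactants: 10 tert-butyl geranyl carbonate
Product: 11 (4aS,6R,8aR)-6-bromo-5,5,8a-trimethylhexahydro-4H-benzo[d][1,3]dioxin-2-one
Conditions: chiral BINOL-derived thiophosphoramide Lewis-base catalyst (10 mol %), 1,3-dibromo-5,5-dimethylhydantoin (0.55 equiv), toluene–CH2Cl2, −78 °C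
Reagents that add atoms: 1,3-dibromo-5,5-dimethylhydantoin, CC1(C)N(Br)C(=O)N(Br)C1=O
Why: Catalytic asymmetric bromonium-induced polyene cyclisation, in which the chiral Lewis base transfers Br+ to one face of the terminal trisubstituted alkene, the E-alkene attacks through a chair transition state and the carbonate carbonyl oxygen traps the tertiary cation with loss of isobutene, which should give equatorial bromine, trans ring fusion and hence all three ring-A stereocentres.

Step 8
Reactants: 11 (4aS,6R,8aR)-6-bromo-5,5,8a-trimethylhexahydro-4H-benzo[d][1,3]dioxin-2-one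
Product: 12 (1R,2S,4R)-4-bromo-2-(hydroxymethyl)-1,3,3-trimethylcyclohexan-1-ol
Conditions: K2CO3, MeOH, 0 °C → rt
Reagents that add atoms: none
Why: Base-catalysed methanolysis (transesterification) of the cyclic carbonate under conditions mild enough to leave the equatorial secondary bromide untouched.

Step 9
Reactants: 12 (1R,2S,4R)-4-bromo-2-(hydroxymethyl)-1,3,3-trimethylcyclohexan-1-ol
Product: 13 (1R,3R,6R)-3-bromo-6-hydroxy-2,2,6-trimethylcyclohexane-1-carbaldehyde
Conditions: TEMPO (10 mol %), PhI(OAc)2 (1.1 equiv), CH2Cl2, rt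
Reagents that add atoms: none
Why: TEMPO/PhI(OAc)2 oxidation, selective for the primary alcohol beside the tertiary one and stopping at the aldehyde, whose equatorial position at the α-carbon is the stable one.

Step 10
Reactants: 13 (1R,3R,6R)-3-bromo-6-hydroxy-2,2,6-trimethylcyclohexane-1-carbaldehyde
Product: 14 (1R,2R,4R)-4-bromo-2-ethynyl-1,3,3-trimethylcyclohexan-1-ol
Conditions: dimethyl (1-diazo-2-oxopropyl)phosphonate, K2CO3, MeOH, 0 °C
Reagents that add atoms: dimethyl (1-diazo-2-oxopropyl)phosphonate, COP(=O)(OC)C(=[N+]=[N-])C(C)=O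
Why: Ohira–Bestmann (Seyferth–Gilbert) homologation, in which the diazophosphonate anion generated in methanol converts the aldehyde into the terminal alkyne at 0 °C, mild enough to limit retro-aldol cleavage or dehydration of the β-hydroxy aldehyde.

Step 11
Reactants: 14 (1R,2R,4R)-4-bromo-2-ethynyl-1,3,3-trimethylcyclohexan-1-ol; 8 (1S,4R,5R,7S)-4-bromo-7-(chloromethyl)-1,5-dimethyl-6,8-dioxabicyclo[3.2.1]octane
Product: 17 (1R,2R,4R)-4-bromo-2-{[(2S,3R,6S)-3-bromo-6-[(1S)-2-chloro-1-hydroxyethyl]-2,6-dimethyloxan-2-yl]ethynyl}-1,3,3-trimethylcyclohexan-1-ol, via dilithium alkoxide-acetylide 15 (not isolated), via aluminium alkoxide-alkynylalane 16 (not isolated)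
Conditions: n-BuLi (2.05 equiv), toluene, −78 → 0 °C; Me2AlCl (2.1 equiv), 0 °C; then 8, toluene, 0 → 45 °C; aq. Rochelle salt
Reagents that add atoms: none
Why: Alkynylalane opening of a bicyclic ketal (C-glycosylation-type substitution at the ketal carbon, as with 1,6-anhydro sugars), in which aluminium binds the less hindered dioxolane oxygen, the C2–O bond ionises with help from the antiperiplanar C3 bromine and the alkynyl group is delivered to C2 on the face the oxygen leaves, anti to bromine, so that the quaternary centre C2 should form with the alkyne cis to the chlorohydrin arm and trans to bromine.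

Step 12
Reactants: 17 (1R,2R,4R)-4-bromo-2-{[(2S,3R,6S)-3-bromo-6-[(1S)-2-chloro-1-hydroxyethyl]-2,6-dimethyloxan-2-yl]ethynyl}-1,3,3-trimethylcyclohexan-1-ol
Product: 18 (1R,2R,4R)-4-bromo-2-{2-[(2S,3R,6S)-3-bromo-6-[(1S)-2-chloro-1-hydroxyethyl]-2,6-dimethyloxan-2-yl]ethyl}-1,3,3-trimethylcyclohexan-1-ol
Conditions: H2 (4 atm), PtO2 (10 mol %), EtOAc, rt
Reagents that add atoms: none
Why: Heterogeneous catalytic hydrogenation of the alkyne to the CH2CH2 link over platinum in a neutral solvent, under which the secondary bromides, the primary chloride and the tertiary ether should survive and no stereocentre is touched.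

Compound list
1 | 2-chloro-N-methoxy-N-methylacetamide | CON(C)C(=O)CCl | starting material
2 | isopropenylmagnesium bromide | CC(=C)[Mg]Br | starting material
3 | 1-chloro-3-methylbut-3-en-2-one | CC(=C)C(=O)CCl | intermediate
4 | (2S)-1-chloro-3-methylbut-3-en-2-ol | C=C(C)[C@H](O)CCl | intermediate
5 | triethyl{[(2S)-1-chloro-3-methylbut-3-en-2-yl]oxy}silane | C=C(C)[C@H](O[Si](CC)(CC)CC)CCl | intermediate
6 | methyl vinyl ketone (but-3-en-2-one) | CC(=O)C=C | starting material
7 | (2S)-2-[(1S)-2-chloro-1-(triethylsilyloxy)ethyl]-2,6-dimethyl-3,4-dihydro-2H-pyran | CC1=CCC[C@](C)(O1)[C@H](O[Si](CC)(CC)CC)CCl | intermediate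
8 | (1S,4R,5R,7S)-4-bromo-7-(chloromethyl)-1,5-dimethyl-6,8-dioxabicyclo[3.2.1]octane | O1[C@]2(C)O[C@](C)([C@H]1CCl)CC[C@H]2Br | intermediate
9 | geraniol, (2E)-3,7-dimethylocta-2,6-dien-1-ol | CC(C)=CCC/C(C)=C/CO | starting material
10 | tert-butyl geranyl carbonate | CC(C)=CCC/C(C)=C/COC(=O)OC(C)(C)C | intermediate
11 | (4aS,6R,8aR)-6-bromo-5,5,8a-trimethylhexahydro-4H-benzo[d][1,3]dioxin-2-one | CC1(C)[C@H](Br)CC[C@@]2(C)OC(=O)OC[C@H]12 | intermediate
12 | (1R,2S,4R)-4-bromo-2-(hydroxymethyl)-1,3,3-trimethylcyclohexan-1-ol | CC1(C)[C@H](Br)CC[C@@](C)(O)[C@@H]1CO | intermediate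
13 | (1R,3R,6R)-3-bromo-6-hydroxy-2,2,6-trimethylcyclohexane-1-carbaldehyde | CC1(C)[C@H](Br)CC[C@@](C)(O)[C@@H]1C=O | intermediate
14 | (1R,2R,4R)-4-bromo-2-ethynyl-1,3,3-trimethylcyclohexan-1-ol | CC1(C)[C@H](Br)CC[C@@](C)(O)[C@@H]1C#C | intermediate
15 | dilithium alkoxide-acetylide of 14 | CC1(C)[C@H](Br)CC[C@@](C)(O[Li])[C@@H]1C#C[Li] | intermediate
16 | O-(dimethylaluminium) alkoxide and C-(dimethylaluminium) acetylide of 14 | CC1(C)[C@H](Br)CC[C@@](C)(O[Al](C)C)[C@@H]1C#C[Al](C)C | intermediate
17 | (1R,2R,4R)-4-bromo-2-{[(2S,3R,6S)-3-bromo-6-[(1S)-2-chloro-1-hydroxyethyl]-2,6-dimethyloxan-2-yl]ethynyl}-1,3,3-trimethylcyclohexan-1-ol | CC1(C)[C@H](Br)CC[C@@](C)(O)[C@@H]1C#C[C@]1(C)O[C@](C)([C@H](O)CCl)CC[C@H]1Br | intermediate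
18 | (1R,2R,4R)-4-bromo-2-{2-[(2S,3R,6S)-3-bromo-6-[(1S)-2-chloro-1-hydroxyethyl]-2,6-dimethyloxan-2-yl]ethyl}-1,3,3-trimethylcyclohexan-1-ol | CC1(C)[C@H](Br)CC[C@@](C)(O)[C@@H]1CC[C@]1(C)O[C@](C)([C@H](O)CCl)CC[C@H]1Br | target

Total steps: 12. Longest linear sequence: 7 steps (steps 1–5, 11, 12; the ring-A branch, steps 6–10, 11, 12, is equally long).

Steps most likely to fail

Step 4. The cycloaddition may be outrun by self-dimerisation or polymerisation of 6, or the alkene faces may be poorly discriminated so that the C6 epimer forms in quantity. The fallback sets out from 4 and fixes C6 by hydroxyl-directed epoxidation instead. Sharpless epoxidation of 4 in its matched sense (Ti(OiPr)4, D-(−)-diisopropyl tartrate, t-BuOOH) should give the erythro epoxy alcohol (1S)-2-chloro-1-[(2S)-2-methyloxiran-2-yl]ethan-1-ol F1. CuI-catalysed opening at the epoxide CH2 with commercial but-3-enylmagnesium bromide at low temperature gives (2S,3S)-1-chloro-3-methyloct-7-ene-2,3-diol F2. Wacker oxidation (PdCl2, CuCl, O2, DMF–H2O) and acid-catalysed intramolecular ketalisation give the frontalin-type ketal (1S,5R,7S)-7-(chloromethyl)-1,5-dimethyl-6,8-dioxabicyclo[3.2.1]octane F3. Bromination of F3 with pyridinium tribromide, through the endocyclic enol ether and anti re-closure, comes back to the route at 8.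

Step 11. The α-bromo ketal may fail to ionise (bromine retards C–O cleavage inductively), the other C–O bond may cleave, or methyl may be transferred from aluminium in place of the alkynyl group. The fallback sets out from 8 and 14, opens the ketal first and changes the carbon nucleophile. Acetolysis of 8 (Ac2O, cat. TMSOTf) gives the ketosyl acetate (2S,3R,6S)-6-[(1S)-1-acetoxy-2-chloroethyl]-3-bromo-2,6-dimethyloxan-2-yl acetate F4 (either anomer serves). Compound 14 is converted (n-BuLi, 2 equiv; Bu3SnCl; aqueous work-up) into (1R,2S,4R)-4-bromo-1,3,3-trimethyl-2-[(tributylstannyl)ethynyl]cyclohexan-1-ol F5. TMSOTf-promoted coupling, with attack on the bromine-bridged oxocarbenium ion anti to the C3 bromine, gives the C1' acetate of 17 F6. DIBAL-H at −78 °C removes the acetate without closing the chlorohydrin to an epoxide and comes back to the route at 17.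

Step 7. Uncatalysed bromonium transfer may erode the enantiomeric purity, or the tertiary cation may lose a proton before the carbonate oxygen closes. The fallback sets out from 10 and replaces asymmetric catalysis by resolution. Cyclisation with the sulfonium reagent Et2SBr·SbCl5Br in MeNO2 at −25 °C gives the racemate, that is 11 together with its enantiomer (4aR,6S,8aS)-6-bromo-5,5,8a-trimethylhexahydro-4H-benzo[d][1,3]dioxin-2-one F7. Methanolysis as in step 8 gives 12 together with its enantiomer (1S,2R,4S)-4-bromo-2-(hydroxymethyl)-1,3,3-trimethylcyclohexan-1-ol F8. Esterification of the primary hydroxyl with (R)-2-methoxy-2-phenylacetic acid (DCC, DMAP) gives the diastereomeric esters [(1S,3R,6R)-3-bromo-6-hydroxy-2,2,6-trimethylcyclohexyl]methyl (R)-2-methoxy-2-phenylacetate F9 (from 12) and [(1R,3S,6S)-3-bromo-6-hydroxy-2,2,6-trimethylcyclohexyl]methyl (R)-2-methoxy-2-phenylacetate F10 (from F8), to be separated by chromatography or crystallisation. K2CO3 in MeOH on F9 comes back to the route at 12.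

Further compounds
F1 | step 4 | (1S)-2-chloro-1-[(2S)-2-methyloxiran-2-yl]ethan-1-ol | C[C@]1(CO1)[C@H](O)CCl
F2 | step 4 | (2S,3S)-1-chloro-3-methyloct-7-ene-2,3-diol | C=CCCC[C@](C)(O)[C@H](O)CCl
F3 | step 4 | (1S,5R,7S)-7-(chloromethyl)-1,5-dimethyl-6,8-dioxabicyclo[3.2.1]octane | O1[C@]2(C)O[C@](C)([C@H]1CCl)CCC2
F4 | step 11 | (2S,3R,6S)-6-[(1S)-1-acetoxy-2-chloroethyl]-3-bromo-2,6-dimethyloxan-2-yl acetate | CC(=O)O[C@]1(C)O[C@](C)([C@H](OC(C)=O)CCl)CC[C@H]1Br
F5 | step 11 | (1R,2S,4R)-4-bromo-1,3,3-trimethyl-2-[(tributylstannyl)ethynyl]cyclohexan-1-ol | CC1(C)[C@H](Br)CC[C@@](C)(O)[C@@H]1C#C[Sn](CCCC)(CCCC)CCCC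
F6 | step 11 | C1' acetate of 17, (1S)-1-[(2S,5R,6S)-5-bromo-6-{[(1R,3R,6R)-3-bromo-6-hydroxy-2,2,6-trimethylcyclohexyl]ethynyl}-2,6-dimethyloxan-2-yl]-2-chloroethyl acetate | CC1(C)[C@H](Br)CC[C@@](C)(O)[C@@H]1C#C[C@]1(C)O[C@](C)([C@H](OC(C)=O)CCl)CC[C@H]1Br
F7 | step 7 | (4aR,6S,8aS)-6-bromo-5,5,8a-trimethylhexahydro-4H-benzo[d][1,3]dioxin-2-one (enantiomer of 11) | CC1(C)[C@@H](Br)CC[C@]2(C)OC(=O)OC[C@@H]12
F8 | step 7 | (1S,2R,4S)-4-bromo-2-(hydroxymethyl)-1,3,3-trimethylcyclohexan-1-ol (enantiomer of 12) | CC1(C)[C@@H](Br)CC[C@](C)(O)[C@H]1CO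
F9 | step 7 | [(1S,3R,6R)-3-bromo-6-hydroxy-2,2,6-trimethylcyclohexyl]methyl (R)-2-methoxy-2-phenylacetate | CC1(C)[C@H](Br)CC[C@@](C)(O)[C@@H]1COC(=O)[C@H](OC)c1ccccc1
F10 | step 7 | [(1R,3S,6S)-3-bromo-6-hydroxy-2,2,6-trimethylcyclohexyl]methyl (R)-2-methoxy-2-phenylacetate | CC1(C)[C@@H](Br)CC[C@](C)(O)[C@H]1COC(=O)[C@H](OC)c1ccccc1
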